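**Plan**

- Locants: isoquinoline atoms are unprimed; primed locants are those of the final naphthalene.
- Feature: in the substituted naphthalene ring (C1'–C4', C4a', C8a') the only unsubstituted carbon is C3', lying between C2' (methyl) and C4' (methoxy). Once N–H is exchanged for N–Cbz and C3'–H for C3'–Br, the bonds C2'–C3' and C3'–C4' are cut together. This removes C3' as dibromocarbene and contracts the ring to the five-membered ring of a 1-aryl-3-methoxy-2-methylindene whose C1' is sp3.
- Further cuts: O–CH3 at C4' (enolate O-methylation), C5–C1' (Friedel–Crafts conjugate addition of isoquinoline C5 to 7-methoxy-2-methylinden-1-one), then N–CO2Bn, C1–H, C1–C8a (Bischler–Napieralski) and C4–aryl (aziridine opening).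
- Forward order: the nitrogen ring is closed first on a symmetrical 3,5-dimethoxyphenyl unit, and the indenone is made from 7-methoxyindan-1-one. The halves are joined at C5–C1' as an aryl–C(sp3) bond, and the second naphthalene ring is completed last by one-carbon ring expansion. One hydrogenolysis then removes bromine and Cbz.
- Stereochemistry: C3 comes from (S)-N-Boc-2-methylaziridine (chiral pool). C1 is set by 1,3-trans-selective hydride reduction of the cyclic imine under control of C3. The centres formed at C1' and C2' are transient.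

Key step: step 10

Assumption: the target structure fixes only C1 and C3 and gives no descriptor for the C5–C1' biaryl axis, so no control of the axis is planned and 20 and 21 are expected as mixtures of the two rotational isomers about it.

**Route**

Step 1
Reactants: 1 1-bromo-3,5-dimethoxybenzene; 2 tert-butyl (S)-2-methylaziridine-1-carboxylate
Product: 4 tert-butyl N-[(2S)-1-(3,5-dimethoxyphenyl)propan-2-yl]carbamate, via aryl Grignard reagent 3 (not isolated)
Conditions: Mg, THF, 45 °C; then CuBr·SMe2 (10 mol %), 2, THF, −30 → 0 °C; aq. NH4Cl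
Reagents that add atoms: none
Why: Copper-catalysed SN2 ring opening of the N-Boc-activated aziridine by the aryl Grignard reagent should occur at the unsubstituted CH2, so the C–N stereocentre of 2 is not touched and appears unchanged as (S) in 4.

Step 2
Reactants: 4 tert-butyl N-[(2S)-1-(3,5-dimethoxyphenyl)propan-2-yl]carbamate
Product: 6 N-[(2S)-1-(3,5-dimethoxyphenyl)propan-2-yl]acetamide, via amine hydrochloride 5 (not isolated)
Conditions: 4 M HCl in dioxane, rt; evaporate; then Ac2O, Et3N, CH2Cl2, 0 °C → rt
Reagents that add atoms: acetic anhydride, CC(=O)OC(C)=O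
Why: Acidolysis of the tert-butyl carbamate followed by N-acetylation of the liberated primary amine is a standard protecting-group exchange that does not involve the stereocentre.

Step 3
Reactants: 6 N-[(2S)-1-(3,5-dimethoxyphenyl)propan-2-yl]acetamide
Product: 7 (3S)-6,8-dimethoxy-1,3-dimethyl-3,4-dihydroisoquinoline
Conditions: POCl3, MeCN, reflux; aq. NaOH work-up
Reagents that add atoms: none
Why: In this Bischler–Napieralski cyclodehydration the activated amide attacks the ring ortho to the side chain, a position activated by one ortho and one para methoxy group; the two ortho positions are equivalent by symmetry, so only the 6,8-dimethoxy isomer can form.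

Step 4
Reactants: 7 (3S)-6,8-dimethoxy-1,3-dimethyl-3,4-dihydroisoquinoline
Product: 8 (1S,3S)-6,8-dimethoxy-1,3-dimethyl-1,2,3,4-tetrahydroisoquinoline
Conditions: LiAlH4, AlMe3, THF, −78 → −20 °C; aq. NaOH work-up
Reagents that add atoms: none
Why: Hydride reduction of the cyclic imine; with AlMe3 bound to nitrogen the 3-methyl group should sit pseudo-axial, and axial hydride delivery to C1 then places the new 1-methyl group trans to it (substrate control from C3, giving 1S), the minor cis isomer being removed by chromatography.

Step 5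
Reactants: 8 (1S,3S)-6,8-dimethoxy-1,3-dimethyl-1,2,3,4-tetrahydroisoquinoline
Product: 9 benzyl (1S,3S)-6,8-dimethoxy-1,3-dimethyl-3,4-dihydroisoquinoline-2(1H)-carboxylate
Conditions: CbzCl, Et3N, CH2Cl2, 0 °C → rt
Reagents that add atoms: benzyl chloroformate, O=C(Cl)OCc1ccccc1
Why: N-Acylation of the secondary amine with a chloroformate gives the carbamate; Cbz is chosen because it should tolerate the Lewis acid of step 8 and the bases of steps 9 and 10 and leaves in the same hydrogenolysis that removes bromine.

Step 6
Reactants: 10 7-methoxyindan-1-one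
Product: 12 racemic 7-methoxy-2-methylindan-1-one, via lithium enolate 11 (not isolated)
Conditions: LiN(SiMe3)2, THF, −78 °C; MeI, −78 → −20 °C
Reagents that add atoms: iodomethane, CI
Why: Enolate formation and SN2 C-methylation at C2, the only enolisable position; the new stereocentre is racemic and is removed in step 7.

Step 7
Reactants: 12 racemic 7-methoxy-2-methylindan-1-one
Product: 14 7-methoxy-2-methyl-1H-inden-1-one, via benzylic bromide 13 (not isolated)
Conditions: NBS, AIBN (cat.), PhCF3, 80 °C; then Et3N, 0 °C → rt
Reagents that add atoms: none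
Why: Wohl–Ziegler radical bromination at the benzylic C3 followed by E1cB dehydrobromination of the β-bromo ketone is the classical two-stage indanone-to-indenone dehydrogenation; the 2-methyl group should temper dimerisation and 14 is used directly.

Step 8
Reactants: 9 benzyl (1S,3S)-6,8-dimethoxy-1,3-dimethyl-3,4-dihydroisoquinoline-2(1H)-carboxylate; 14 7-methoxy-2-methyl-1H-inden-1-one
Product: 15 benzyl (1S,3S)-6,8-dimethoxy-5-(4-methoxy-2-methyl-3-oxo-2,3-dihydro-1H-inden-1-yl)-1,3-dimethyl-3,4-dihydroisoquinoline-2(1H)-carboxylate (mixture of epimers at C1' and C2')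
Conditions: Sc(OTf)3 (10 mol %), CH2Cl2–(CF3)2CHOH, 0 °C → rt, slow addition of 14
Reagents that add atoms: none
Why: In this Lewis-acid-catalysed Friedel–Crafts conjugate addition, Sc(OTf)3 held between the carbonyl and the peri-methoxy group activates C3 of the indenone (the future C1'), and the arene of 9 should attack through C5, which is para to the 8-methoxy and ortho to the 6-methoxy group, rather than through C7 between two methoxy groups; the new stereocentres at C1' and C2' form without control and are carried on as a mixture, since C2' is planarised in step 9 and C1' in step 10.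

Step 9
Reactants: 15 benzyl (1S,3S)-6,8-dimethoxy-5-(4-methoxy-2-methyl-3-oxo-2,3-dihydro-1H-inden-1-yl)-1,3-dimethyl-3,4-dihydroisoquinoline-2(1H)-carboxylate
Product: 17 benzyl (1S,3S)-5-(3,4-dimethoxy-2-methyl-1H-inden-1-yl)-6,8-dimethoxy-1,3-dimethyl-3,4-dihydroisoquinoline-2(1H)-carboxylate (either C1' epimer), via potassium enolate 16 (not isolated)
Conditions: KN(SiMe3)2 (1.05 equiv), THF–DMPU, −78 °C; Me2SO4, −78 → 0 °C
Reagents that add atoms: dimethyl sulfate, COS(=O)(=O)OC
Why: O-Alkylation of a potassium enolate with a hard electrophile in a dipolar medium; the enolate carbon C2' is fully substituted and flanked by the bulky C1' aryl group, so methylation should occur on oxygen, and preforming the enolate with one equivalent of base before a rapid quench limits deprotonation of the product at C1'.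

Step 10
Reactants: 17 benzyl (1S,3S)-5-(3,4-dimethoxy-2-methyl-1H-inden-1-yl)-6,8-dimethoxy-1,3-dimethyl-3,4-dihydroisoquinoline-2(1H)-carboxylate; 18 bromoform
Product: 20 benzyl (1S,3S)-5-(3-bromo-4,5-dimethoxy-2-methylnaphthalen-1-yl)-6,8-dimethoxy-1,3-dimethyl-3,4-dihydroisoquinoline-2(1H)-carboxylate, via dibromocyclopropane adduct 19 (not isolated)
Conditions: CHBr3 (2 equiv), KOtBu (3 equiv, added in portions last), toluene–pentane, −20 °C → rt
Reagents that add atoms: bromoform (compound 18), BrC(Br)Br
Why: Dibromocarbene, formed by α-elimination from 18 with KOtBu, should add in a concerted cheletropic [2+1] step to the C2'=C4' enol-ether bond of 17, the most nucleophilic π bond present, from the face opposite the isoquinoline group at C1', closing the three-membered ring of 19. The methoxy group on the cyclopropane then drives loss of one bromide with disrotatory two-electron electrocyclic opening of the C2'–C4' bond, so the six-membered ring arises by expansion of the five-membered ring with C3' inserted between C2' and C4', not by a cyclisation, and removal of the doubly benzylic C1' proton from the methoxy-stabilised allyl cation aromatises it to 20. The closest known reactions are the dihalocarbene ring expansions of indenes and of indanone-derived enol ethers to 2-halonaphthalenes and 2-halo-1-naphthols (Ciamician–Dennstedt-type one-carbon insertion). No new stereocentre is formed: C1' is planarised, so both C1' epimers of 17 converge on 20, and C1 and C3 are remote and untouched. The step needs chemoselectivity for the tetrasubstituted enol ether over the methoxyarenes, the benzyl group and the carbamate, which the electrophilic carbene supplies by reacting with the most electron-rich alkene. It also needs the double bond to stay at C2'=C4' so that carbon enters next to the methoxy group; this is secured because the enol-ether tautomer conjugated with the benzo ring is the favoured indene isomer, the C1' proton is shielded by the di-ortho-substituted aryl group, and the base meets a mixture in which bromoform is by far the stronger acid.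

Step 11
Reactants: 20 benzyl (1S,3S)-5-(3-bromo-4,5-dimethoxy-2-methylnaphthalen-1-yl)-6,8-dimethoxy-1,3-dimethyl-3,4-dihydroisoquinoline-2(1H)-carboxylate
Product: 21 (1S,3S)-5-(4,5-dimethoxy-2-methylnaphthalen-1-yl)-6,8-dimethoxy-1,3-dimethyl-1,2,3,4-tetrahydroisoquinoline
Conditions: H2 (3 bar), 10% Pd/C, Et3N, EtOAc–EtOH, rt
Reagents that add atoms: none
Why: Heterogeneous palladium-catalysed hydrogenolysis should cleave the aryl C–Br bond (hydrodebromination, HBr taken up by Et3N) and the benzyl C–O bond of the carbamate, whose carbamic acid loses CO2; the ring C1–N bond of tetrahydroisoquinolines is stable under these conditions, so C1 and C3 are unchanged.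

**Compound list**

1 | 1-bromo-3,5-dimethoxybenzene | COc1cc(Br)cc(OC)c1 | starting material
2 | tert-butyl (S)-2-methylaziridine-1-carboxylate | C[C@H]1CN1C(=O)OC(C)(C)C | starting material
3 | 3,5-dimethoxyphenylmagnesium bromide | COc1cc([Mg]Br)cc(OC)c1 | intermediate
4 | tert-butyl N-[(2S)-1-(3,5-dimethoxyphenyl)propan-2-yl]carbamate | COc1cc(C[C@H](C)NC(=O)OC(C)(C)C)cc(OC)c1 | intermediate
5 | (2S)-1-(3,5-dimethoxyphenyl)propan-2-amine hydrochloride | COc1cc(C[C@H](C)N)cc(OC)c1.Cl | intermediate
6 | N-[(2S)-1-(3,5-dimethoxyphenyl)propan-2-yl]acetamide | COc1cc(C[C@H](C)NC(C)=O)cc(OC)c1 | intermediate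
7 | (3S)-6,8-dimethoxy-1,3-dimethyl-3,4-dihydroisoquinoline | COc1cc(OC)c2c(c1)C[C@H](C)N=C2C | intermediate
8 | (1S,3S)-6,8-dimethoxy-1,3-dimethyl-1,2,3,4-tetrahydroisoquinoline | COc1cc(OC)c2c(c1)C[C@H](C)N[C@H]2C | intermediate
9 | benzyl (1S,3S)-6,8-dimethoxy-1,3-dimethyl-3,4-dihydroisoquinoline-2(1H)-carboxylate | COc1cc(OC)c2c(c1)C[C@H](C)N(C(=O)OCc1ccccc1)[C@H]2C | intermediate
10 | 7-methoxyindan-1-one | COc1cccc2CCC(=O)c12 | starting material
11 | lithium 7-methoxy-3H-inden-1-olate (lithium enolate of 10) | COc1cccc2CC=C([O-])c12.[Li+] | intermediate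
12 | 7-methoxy-2-methylindan-1-one (racemic) | COc1cccc2CC(C)C(=O)c12 | intermediate
13 | 3-bromo-7-methoxy-2-methylindan-1-one | COc1cccc2C(Br)C(C)C(=O)c12 | intermediate
14 | 7-methoxy-2-methyl-1H-inden-1-one | COc1cccc2C=C(C)C(=O)c12 | intermediate
15 | benzyl (1S,3S)-6,8-dimethoxy-5-(4-methoxy-2-methyl-3-oxo-2,3-dihydro-1H-inden-1-yl)-1,3-dimethyl-3,4-dihydroisoquinoline-2(1H)-carboxylate (epimer mixture at C1' and C2') | COc1cc(OC)c2c(c1C1C(C)C(=O)c3c(OC)cccc13)C[C@H](C)N(C(=O)OCc1ccccc1)[C@H]2C | intermediate
16 | potassium enolate of 15 (C2'=C4' enolate) | COc1cc(OC)c2c(c1C1C(C)=C([O-])c3c(OC)cccc13)C[C@H](C)N(C(=O)OCc1ccccc1)[C@H]2C.[K+] | intermediate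
17 | benzyl (1S,3S)-5-(3,4-dimethoxy-2-methyl-1H-inden-1-yl)-6,8-dimethoxy-1,3-dimethyl-3,4-dihydroisoquinoline-2(1H)-carboxylate (either C1' epimer) | COc1cc(OC)c2c(c1C1C(C)=C(OC)c3c(OC)cccc13)C[C@H](C)N(C(=O)OCc1ccccc1)[C@H]2C | intermediate
18 | bromoform | BrC(Br)Br | starting material
19 | benzyl (1S,3S)-5-(1,1-dibromo-1a,2-dimethoxy-6a-methyl-1,1a,6,6a-tetrahydrocyclopropa[a]inden-6-yl)-6,8-dimethoxy-1,3-dimethyl-3,4-dihydroisoquinoline-2(1H)-carboxylate | COc1cc(OC)c2c(c1C1C3(C)C(Br)(Br)C3(OC)c4c(OC)cccc14)C[C@H](C)N(C(=O)OCc1ccccc1)[C@H]2C | intermediate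
20 | benzyl (1S,3S)-5-(3-bromo-4,5-dimethoxy-2-methylnaphthalen-1-yl)-6,8-dimethoxy-1,3-dimethyl-3,4-dihydroisoquinoline-2(1H)-carboxylate | COc1cc(OC)c2c(c1-c1c(C)c(Br)c(OC)c3c(OC)cccc13)C[C@H](C)N(C(=O)OCc1ccccc1)[C@H]2C | intermediate
21 | (1S,3S)-5-(4,5-dimethoxy-2-methylnaphthalen-1-yl)-6,8-dimethoxy-1,3-dimethyl-1,2,3,4-tetrahydroisoquinoline | COc1cc(OC)c2c(c1-c1c(C)cc(OC)c3c(OC)cccc13)C[C@H](C)N[C@H]2C | target

**Step count**

Total: 11 steps. Longest linear sequence: 9 steps (steps 1–5 and 8–11 from 1). The indenone branch (steps 6–7) joins at step 8.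

**Steps most likely to fail**

Step 8. Bond formation at the crowded C5 may be slow, so that acid-promoted oligomerisation of the indenone wins. Attack may also occur through C7, or the Lewis acid may ionise the benzylic C1–N bond and scramble C1.
Fallback: the acid-catalysed arene substitution is replaced by an organocopper conjugate addition whose regiochemistry is fixed by a halogen. Setting out from 9, iodination with N-iodosuccinimide (cat. CF3CO2H, MeCN) should give the 5-iodo carbamate F1. Iodine–magnesium exchange with iPrMgCl·LiCl (THF, 0 °C) gives the arylmagnesium chloride F2. This adds 1,4 to indenone 14 under CuBr·SMe2 catalysis at −40 °C, and protonation on work-up returns the route at 15.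

Step 10. The base may move the indene double bond before the carbene is captured, so that carbon enters on the wrong side of C2'. Cyclopropanation of the crowded tetrasubstituted alkene may stall, the allyl cation may collapse by O-demethylation, or excess carbene may attack the electron-rich naphthalene formed.
Fallback: the same two bonds (C2'–C3' and C3'–C4') are made without strong base and without a halogen to remove. Setting out from 15, Me3SiOTf/Et3N gives the trimethylsilyl enol ether F3. Simmons–Smith cyclopropanation (Et2Zn, CH2I2) gives the siloxycyclopropane F4. FeCl3 in DMF opens the inner cyclopropane bond oxidatively to the ring-expanded β-chloro ketone F5. NaOAc in MeOH removes HCl and the resulting dienone tautomerises to the naphthol F6. MeI/K2CO3 gives the naphthyl methyl ether F7, and hydrogenolysis of its Cbz group (H2, Pd/C) comes back to the route at 21.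

Step 9. Methylation on carbon (C2') may compete with methylation on oxygen. Proton exchange between unreacted enolate and the acidic indene product, followed by methylation at C1', is a further risk.
Fallback: the enol ether is made under acid catalysis with no carbanion involved. Setting out from 15, HC(OMe)3 with catalytic p-toluenesulfonic acid in MeOH gives the dimethyl ketal F8. Me3SiOTf/iPr2NEt then removes one methoxy group and the C2' proton to give the conjugated enol ether, returning at 17.

**Further compounds**

F1 | step 8 | benzyl (1S,3S)-5-iodo-6,8-dimethoxy-1,3-dimethyl-3,4-dihydroisoquinoline-2(1H)-carboxylate | COc1cc(OC)c2c(c1I)C[C@H](C)N(C(=O)OCc1ccccc1)[C@H]2C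
F2 | step 8 | [(1S,3S)-2-benzyloxycarbonyl-6,8-dimethoxy-1,3-dimethyl-1,2,3,4-tetrahydroisoquinolin-5-yl]magnesium chloride | COc1cc(OC)c2c(c1[Mg]Cl)C[C@H](C)N(C(=O)OCc1ccccc1)[C@H]2C
F3 | step 10 | benzyl (1S,3S)-6,8-dimethoxy-5-(4-methoxy-2-methyl-3-trimethylsilyloxy-1H-inden-1-yl)-1,3-dimethyl-3,4-dihydroisoquinoline-2(1H)-carboxylate | COc1cc(OC)c2c(c1C1C(C)=C(O[Si](C)(C)C)c3c(OC)cccc13)C[C@H](C)N(C(=O)OCc1ccccc1)[C@H]2C
F4 | step 10 | benzyl (1S,3S)-6,8-dimethoxy-5-(2-methoxy-6a-methyl-1a-trimethylsilyloxy-1,1a,6,6a-tetrahydrocyclopropa[a]inden-6-yl)-1,3-dimethyl-3,4-dihydroisoquinoline-2(1H)-carboxylate | COc1cc(OC)c2c(c1C1C3(C)CC3(O[Si](C)(C)C)c4c(OC)cccc14)C[C@H](C)N(C(=O)OCc1ccccc1)[C@H]2C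
F5 | step 10 | benzyl (1S,3S)-5-(2-chloro-5-methoxy-2-methyl-4-oxo-1,2,3,4-tetrahydronaphthalen-1-yl)-6,8-dimethoxy-1,3-dimethyl-3,4-dihydroisoquinoline-2(1H)-carboxylate | COc1cc(OC)c2c(c1C1C(C)(Cl)CC(=O)c3c(OC)cccc13)C[C@H](C)N(C(=O)OCc1ccccc1)[C@H]2C
F6 | step 10 | benzyl (1S,3S)-5-(4-hydroxy-5-methoxy-2-methylnaphthalen-1-yl)-6,8-dimethoxy-1,3-dimethyl-3,4-dihydroisoquinoline-2(1H)-carboxylate | COc1cc(OC)c2c(c1-c1c(C)cc(O)c3c(OC)cccc13)C[C@H](C)N(C(=O)OCc1ccccc1)[C@H]2C
F7 | step 10 | benzyl (1S,3S)-5-(4,5-dimethoxy-2-methylnaphthalen-1-yl)-6,8-dimethoxy-1,3-dimethyl-3,4-dihydroisoquinoline-2(1H)-carboxylate | COc1cc(OC)c2c(c1-c1c(C)cc(OC)c3c(OC)cccc13)C[C@H](C)N(C(=O)OCc1ccccc1)[C@H]2C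
F8 | step 9 | benzyl (1S,3S)-6,8-dimethoxy-1,3-dimethyl-5-(3,3,4-trimethoxy-2-methyl-2,3-dihydro-1H-inden-1-yl)-3,4-dihydroisoquinoline-2(1H)-carboxylate | COc1cc(OC)c2c(c1C1C(C)C(OC)(OC)c3c(OC)cccc13)C[C@H](C)N(C(=O)OCc1ccccc1)[C@H]2C
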